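## Retrosynthetic overview

1. Testudinariol A ⇒ two carbonyl-ene closures (both cyclopentanols, formed last) of a C2-symmetric bis(oxanyl) dialdehyde.
2. That dialdehyde ⇒ two catalyst-controlled oxa-Michael closures (both oxane rings, formed first) of an acyclic, stereocentre-free C30 bis(hydroxy enal), a 26,29-dioxo-27,28-dihydroxysqualene.
3. The C30 chain ⇒ two-directional directed aldol condensation of a C14 dialdehyde with the aza-enolate of 6-methylhept-5-enal tert-butylimine (from acetaldehyde tert-butylimine and homoprenyl bromide).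
4. The C14 dialdehyde ⇒ double Johnson–Claisen rearrangement (sets both trisubstituted alkenes) of the bis-allylic diol made from succinaldehyde and a 2-lithioallyl silyl ether.
5. Ring order: oxane, oxane (one operation), then cyclopentane, cyclopentane (one operation); all eight stereocentres arise in these two operations.

Assumption: the presumed biosynthesis is read as oxa-Michael closure of each oxane (27-OH/28-OH onto the 26-/29-enal) followed by carbonyl-ene closure of each cyclopentanol; squalene numbering (C-1 to C-30) is used for positions.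

Assumption: 9-amino-9-deoxy-epi-quinidine is taken to deliver oxygen to the Re face of C-7 and C-18 (quinuclidine-side delivery in the E-iminium ion); the quinine-derived pseudoenantiomer gives the mirror-image series.

TBS = tert-butyldimethylsilyl.

## Route

Step 1
Reactants: 1 2,5-dimethoxytetrahydrofuran (cis/trans mixture)
Product: 2 butanedial (succinaldehyde)
Conditions: H2O, 90 °C, 2 h; distil off MeOH/H2O; toluene azeotrope; vacuum distillation; use at once
Reagents that add atoms: water, O
Why: Thermal acetal hydrolysis of the cyclic bis-acetal releases monomeric succinaldehyde while methanol is driven off by distillation, and no stereocentre is formed.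

Step 2
Reactants: 3 2-bromoprop-2-en-1-ol
Product: 4 [(2-bromoprop-2-en-1-yl)oxy](tert-butyl)dimethylsilane
Conditions: TBSCl, imidazole, CH2Cl2, 0 to 23 °C
Reagents that add atoms: tert-butyldimethylsilyl chloride (TBSCl), CC(C)(C)[Si](C)(C)Cl
Why: Imidazole-promoted silyl ether protection masks the primary allylic hydroxyl for the organolithium, Claisen, hydride and aza-enolate steps, and no stereocentre is formed.

Step 3
Reactants: 4 [(2-bromoprop-2-en-1-yl)oxy](tert-butyl)dimethylsilane; 2 butanedial
Product: 6 2,7-bis(TBSOCH2)octa-1,7-diene-3,6-diol (rac/meso mixture), via vinyllithium 5 (not isolated)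
Conditions: 4 (2.4 equiv), t-BuLi (4.8 equiv), Et2O, −78 °C; then 2 (1.0 equiv), −78 to −20 °C; H2O
Reagents that add atoms: none
Why: Bromine–lithium exchange gives an alkenyllithium that adds 1,2 to both aldehydes (two-directional carbonyl addition), and the two carbinol centres form without control, which does not matter because both are erased in step 4.

Step 4
Reactants: 6 2,7-bis(TBSOCH2)octa-1,7-diene-3,6-diol
Product: 8 diethyl (4Z,8Z)-4,9-bis(TBSOCH2)dodeca-4,8-dienedioate, via bis(ketene acetal) 7 (not isolated)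
Conditions: MeC(OEt)3 (12 equiv), EtCO2H (0.2 equiv), 140 °C, 3 h, EtOH distilled off
Reagents that add atoms: triethyl orthoacetate, CCOC(C)(OCC)OCC
Why: Double Johnson–Claisen (orthoester Claisen) rearrangement through chair transition states with the C-12/C-13 chain equatorial places each new CH2CH2CO2Et arm trans to that chain, so both diastereomers of 6 converge on the single squalene-type alkene geometry (Z by CIP because of the CH2OTBS group) and no stereocentre remains.

Step 5
Reactants: 8 diethyl (4Z,8Z)-4,9-bis(TBSOCH2)dodeca-4,8-dienedioate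
Product: 9 (4Z,8Z)-4,9-bis(TBSOCH2)dodeca-4,8-dienedial
Conditions: i-Bu2AlH (2.2 equiv), CH2Cl2, −78 °C, 1 h; cold 1 M HCl
Reagents that add atoms: none
Why: Partial ester reduction by i-Bu2AlH stops at the aluminium hemiacetal at −78 °C, which collapses to the aldehyde on acidic work-up while silyl ethers and alkenes are untouched, and no stereocentre is formed.

Step 6
Reactants: 10 (E)-N-tert-butylethanimine (acetaldehyde N-tert-butylimine); 11 5-bromo-2-methylpent-2-ene
Product: 13 (E)-N-tert-butyl-6-methylhept-5-en-1-imine, via azaallyllithium 12 (not isolated)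
Conditions: LiN(i-Pr)2 (1.05 equiv), THF, 0 °C; then 11, −78 to 23 °C; distil
Reagents that add atoms: none
Why: Metalloenamine (aza-enolate) C-alkylation by the primary homoallylic bromide gives the monoalkylated aldimine, the bulky N-tert-butyl group suppressing N-alkylation and self-condensation, and no stereocentre is formed.

Step 7
Reactants: 13 (E)-N-tert-butyl-6-methylhept-5-en-1-imine; 9 (4Z,8Z)-4,9-bis(TBSOCH2)dodeca-4,8-dienedial
Product: 16 (2E,6Z,10Z,14E)-6,11-bis(TBSOCH2)-2,15-bis(4-methylpent-3-en-1-yl)hexadeca-2,6,10,14-tetraenedial, via azaallyllithium 14 (not isolated), via bis(hydroxy imine) 15 (not isolated)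
Conditions: 13 (2.6 equiv), LiN(i-Pr)2 (2.5 equiv), THF, 0 °C; 9 (1.0 equiv), −78 °C, 1 h; H2O; then aq. (CO2H)2, hexane, 23 °C, 12 h
Reagents that add atoms: water, O
Why: Two-directional directed aldol condensation (Wittig metalloenamine method) in which the azaallyllithium adds to both aldehydes at −78 °C and aqueous oxalic acid then dehydrates the β-hydroxy imines through their enamine tautomers and hydrolyses the imines to the thermodynamically favoured (E)-2-alkyl enals, so the transient carbinol centres of 15 disappear.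

Step 8
Reactants: 16 (2E,6Z,10Z,14E)-6,11-bis(TBSOCH2)-2,15-bis(4-methylpent-3-en-1-yl)hexadeca-2,6,10,14-tetraenedial
Product: 17 (2E,6Z,10Z,14E)-6,11-bis(hydroxymethyl)-2,15-bis(4-methylpent-3-en-1-yl)hexadeca-2,6,10,14-tetraenedial
Conditions: HF·pyridine, pyridine, THF, 0 °C, 3 h; NaHCO3; rapid chromatography on neutral silica
Reagents that add atoms: none
Why: Fluoride-mediated silyl ether cleavage under pyridine-buffered, weakly acidic conditions frees both primary allylic alcohols without the base or strong acid that would start an uncatalysed racemic oxa-Michael closure of the hindered α-branched enals, and no stereocentre is formed.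

Step 9
Reactants: 17 (2E,6Z,10Z,14E)-6,11-bis(hydroxymethyl)-2,15-bis(4-methylpent-3-en-1-yl)hexadeca-2,6,10,14-tetraenedial
Product: 18 1,4-bis{(3Z,6R)-6-[(2R)-6-methyl-1-oxohept-5-en-2-yl]oxan-3-ylidene}butane
Conditions: 9-amino-9-deoxy-epi-quinidine (40 mol%), CF3CO2H (60 mol%), toluene (0.02 M), 23 °C, 48 h; filter through silica
Reagents that add atoms: none
Why: Proposed new method: a two-directional iminium-ion-catalysed 6-exo oxa-Michael addition in which the primary amine condenses with each α-branched enal, the quinuclidinium trifluoroacetate relays the 27-/28-hydroxyl onto the Re face of C-7/C-18 and returns the same proton to C-6/C-19 of the resulting enamine from the same face (net syn addition of O–H across the E alkene, giving 6R,7R at both ends), the closest known reactions being cinchona primary-amine-catalysed hetero-Michael/protonation and epoxidation of α-branched enals and amine-catalysed intramolecular oxa-Michael closure of hydroxy enones, and the two independent catalyst-controlled events raise the ee of the C2 product by leaving the minor antipode mainly in a separable meso-type diastereomer.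

Step 10
Reactants: 18 1,4-bis{(3Z,6R)-6-[(2R)-6-methyl-1-oxohept-5-en-2-yl]oxan-3-ylidene}butane
Product: 19 testudinariol A, 1,4-bis{(3Z,6R)-6-[(1S,2S,3R)-2-hydroxy-3-(prop-1-en-2-yl)cyclopentyl]oxan-3-ylidene}butane
Conditions: Me2AlCl (4.0 equiv), CH2Cl2, −78 to −40 °C, 2 h; cold 1 M HCl
Reagents that add atoms: none
Why: Two Lewis-acid-promoted intramolecular carbonyl-ene reactions in which each aluminium-bound aldehyde is attacked by C-3 of the isopropylidene alkene through a closed six-centre transition state cis-fused to the forming five-membered ring, so hydroxyl and isopropenyl emerge cis, while the oxanyl group on the existing C-6 centre sits anti to the bulky O–Al unit, so hydroxyl and oxanyl emerge trans, which fixes C-26 (S) and C-3 (R) from C-6 and gives the (1S,2S,3R) cyclopentanols.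

## Compound list

1 | 2,5-dimethoxytetrahydrofuran (cis/trans mixture) | COC1CCC(OC)O1 | starting material
2 | butanedial (succinaldehyde) | O=CCCC=O | intermediate
3 | 2-bromoprop-2-en-1-ol | OCC(Br)=C | starting material
4 | [(2-bromoprop-2-en-1-yl)oxy](tert-butyl)dimethylsilane | C=C(Br)CO[Si](C)(C)C(C)(C)C | intermediate
5 | tert-butyl[(2-lithioprop-2-en-1-yl)oxy]dimethylsilane (vinyllithium) | [Li]C(=C)CO[Si](C)(C)C(C)(C)C | intermediate
6 | 2,7-bis({[tert-butyl(dimethyl)silyl]oxy}methyl)octa-1,7-diene-3,6-diol (rac/meso mixture) | C=C(CO[Si](C)(C)C(C)(C)C)C(O)CCC(O)C(=C)CO[Si](C)(C)C(C)(C)C | intermediate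
7 | 3,6-bis[(1-ethoxyethenyl)oxy]-2,7-bis({[tert-butyl(dimethyl)silyl]oxy}methyl)octa-1,7-diene (bis(ketene acetal)) | C=C(OCC)OC(CCC(OC(=C)OCC)C(=C)CO[Si](C)(C)C(C)(C)C)C(=C)CO[Si](C)(C)C(C)(C)C | intermediate
8 | diethyl (4Z,8Z)-4,9-bis({[tert-butyl(dimethyl)silyl]oxy}methyl)dodeca-4,8-dienedioate | CCOC(=O)CC/C(CO[Si](C)(C)C(C)(C)C)=C/CC/C=C(CO[Si](C)(C)C(C)(C)C)/CCC(=O)OCC | intermediate
9 | (4Z,8Z)-4,9-bis({[tert-butyl(dimethyl)silyl]oxy}methyl)dodeca-4,8-dienedial | O=CCC/C(CO[Si](C)(C)C(C)(C)C)=C/CC/C=C(CO[Si](C)(C)C(C)(C)C)/CCC=O | intermediate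
10 | (E)-N-tert-butylethanimine (acetaldehyde N-tert-butylimine) | C/C=N/C(C)(C)C | starting material
11 | 5-bromo-2-methylpent-2-ene (homoprenyl bromide) | CC(C)=CCCBr | starting material
12 | lithium N-tert-butyl-N-ethenylamide (azaallyllithium) | [Li]N(C=C)C(C)(C)C | intermediate
13 | (E)-N-tert-butyl-6-methylhept-5-en-1-imine | CC(C)=CCCC/C=N/C(C)(C)C | intermediate
14 | lithium N-tert-butyl-N-(6-methylhepta-1,5-dien-1-yl)amide (azaallyllithium) | [Li]N(C=CCCC=C(C)C)C(C)(C)C | intermediate
15 | (6Z,10Z)-1,16-bis(tert-butylimino)-6,11-bis({[tert-butyl(dimethyl)silyl]oxy}methyl)-2,15-bis(4-methylpent-3-en-1-yl)hexadeca-6,10-diene-3,14-diol (diastereomer mixture) | CC(C)(C)N=CC(CCC=C(C)C)C(O)CC/C(CO[Si](C)(C)C(C)(C)C)=C/CC/C=C(CO[Si](C)(C)C(C)(C)C)/CCC(O)C(CCC=C(C)C)C=NC(C)(C)C | intermediate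
16 | (2E,6Z,10Z,14E)-6,11-bis({[tert-butyl(dimethyl)silyl]oxy}methyl)-2,15-bis(4-methylpent-3-en-1-yl)hexadeca-2,6,10,14-tetraenedial | O=C/C(CCC=C(C)C)=C/CC/C(CO[Si](C)(C)C(C)(C)C)=C/CC/C=C(CO[Si](C)(C)C(C)(C)C)/CC/C=C(/C=O)CCC=C(C)C | intermediate
17 | (2E,6Z,10Z,14E)-6,11-bis(hydroxymethyl)-2,15-bis(4-methylpent-3-en-1-yl)hexadeca-2,6,10,14-tetraenedial | O=C/C(CCC=C(C)C)=C/CC/C(CO)=C/CC/C=C(CO)/CC/C=C(/C=O)CCC=C(C)C | intermediate
18 | 1,4-bis{(3Z,6R)-6-[(2R)-6-methyl-1-oxohept-5-en-2-yl]oxan-3-ylidene}butane | O=C[C@H](CCC=C(C)C)[C@H]1CC/C(=C/CC/C=C2/CC[C@H]([C@H](C=O)CCC=C(C)C)OC2)CO1 | intermediate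
19 | testudinariol A, 1,4-bis{(3Z,6R)-6-[(1S,2S,3R)-2-hydroxy-3-(prop-1-en-2-yl)cyclopentyl]oxan-3-ylidene}butane | C=C(C)[C@H]1CC[C@H]([C@H]2CC/C(=C/CC/C=C3/CC[C@H]([C@H]4CC[C@H](C(=C)C)[C@@H]4O)OC3)CO2)[C@H]1O | target

## Step count and risks

Total steps: 10.

Longest linear sequence: 8 steps (3 → 4 → 6 → 8 → 9 → 16 → 17 → 18 → 19; steps 2, 3, 4, 5, 7, 8, 9, 10).

**Most likely to fail, first: step 9.** Iminium formation with the α-branched enals may be slow. The sense and level of induction at C-7/C-18 and the face of protonation at C-6/C-19 are unproven, and four centres must come out right at once.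

The fallback sets out from 16 and comes back at 18. NaBH4/CeCl3·7H2O (MeOH, 0 °C) reduces both enals 1,2 to the bis(allylic alcohol) F1. ClCO2Me/pyridine gives the bis(methyl carbonate) F2. HF·pyridine frees the diol bis(carbonate) F3. Pd2(dba)3·CHCl3 with the (R,R)-DACH-phenyl Trost ligand (enantiomer chosen for the 6R ether) in CH2Cl2 then closes both oxanes by asymmetric allylic etherification; 6-exo attack of the hydroxyl on C-7 of the π-allyl sets C-7 and C-18 and gives 1,4-bis[(3Z,6R)-6-(6-methylhepta-1,5-dien-2-yl)oxan-3-ylidene]butane F4. 9-BBN hydroboration of the two 1,1-disubstituted alkenes followed by NaOH/H2O2 adds anti to the allylic C–O bond by acyclic 1,2-induction; this sets C-6 and C-19 and gives the diol 1,4-bis{(3Z,6R)-6-[(2S)-1-hydroxy-6-methylhept-5-en-2-yl]oxan-3-ylidene}butane F5. Dess–Martin periodinane/NaHCO3 oxidises F5 to 18.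

**Second: step 7.** Two aldol additions to an enolisable dialdehyde are needed, and retro-aldol or incomplete dehydration of the β-hydroxy imines would give mixtures.

The fallback sets out from 13 (with 9) and comes back at 16. Compound 13 is deprotonated with LiN(i-Pr)2 and C-silylated with Me3SiCl to N-tert-butyl-6-methyl-2-(trimethylsilyl)hept-5-en-1-imine F6. Its lithio derivative (s-BuLi, THF, −78 °C) adds to 9 and loses Me3SiOLi in a Peterson olefination. This gives the bis(α,β-unsaturated tert-butylimine) F7 directly, with no β-hydroxy imine to dehydrate. Aqueous oxalic acid hydrolyses F7 to 16.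

**Third: step 3.** Succinaldehyde oligomerises, the mono-adduct alkoxide can close onto the second aldehyde as a lactolate, and the β-silyloxy alkenyllithium can eliminate on warming.

The fallback sets out from 4 and comes back at 6. Vinyllithium 5 (from 4 and t-BuLi) is added to N,N'-dimethoxy-N,N'-dimethylbutanediamide (the bis-Weinreb amide of succinic acid), whose chelated tetrahedral adducts can neither cyclise nor over-add. This gives the bis-enone 2,7-bis(TBSOCH2)octa-1,7-diene-3,6-dione F8. NaBH4/CeCl3·7H2O (1,2-reduction) gives 6.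

## Further compounds

F1 | step 9 | (2E,6Z,10Z,14E)-6,11-bis({[tert-butyl(dimethyl)silyl]oxy}methyl)-2,15-bis(4-methylpent-3-en-1-yl)hexadeca-2,6,10,14-tetraene-1,16-diol | OC/C(CCC=C(C)C)=C/CC/C(CO[Si](C)(C)C(C)(C)C)=C/CC/C=C(CO[Si](C)(C)C(C)(C)C)/CC/C=C(/CO)CCC=C(C)C
F2 | step 9 | (2E,6Z,10Z,14E)-6,11-bis({[tert-butyl(dimethyl)silyl]oxy}methyl)-2,15-bis(4-methylpent-3-en-1-yl)hexadeca-2,6,10,14-tetraene-1,16-diyl dimethyl biscarbonate | COC(=O)OC/C(CCC=C(C)C)=C/CC/C(CO[Si](C)(C)C(C)(C)C)=C/CC/C=C(CO[Si](C)(C)C(C)(C)C)/CC/C=C(/COC(=O)OC)CCC=C(C)C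
F3 | step 9 | (2E,6Z,10Z,14E)-6,11-bis(hydroxymethyl)-2,15-bis(4-methylpent-3-en-1-yl)hexadeca-2,6,10,14-tetraene-1,16-diyl dimethyl biscarbonate | COC(=O)OC/C(CCC=C(C)C)=C/CC/C(CO)=C/CC/C=C(CO)/CC/C=C(/COC(=O)OC)CCC=C(C)C
F4 | step 9 | 1,4-bis[(3Z,6R)-6-(6-methylhepta-1,5-dien-2-yl)oxan-3-ylidene]butane | C=C(CCC=C(C)C)[C@H]1CC/C(=C/CC/C=C2/CC[C@H](C(=C)CCC=C(C)C)OC2)CO1
F5 | step 9 | 1,4-bis{(3Z,6R)-6-[(2S)-1-hydroxy-6-methylhept-5-en-2-yl]oxan-3-ylidene}butane | OC[C@H](CCC=C(C)C)[C@H]1CC/C(=C/CC/C=C2/CC[C@H]([C@H](CO)CCC=C(C)C)OC2)CO1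
F6 | step 7 | N-tert-butyl-6-methyl-2-(trimethylsilyl)hept-5-en-1-imine (racemic) | CC(C)=CCCC([Si](C)(C)C)/C=N/C(C)(C)C
F7 | step 7 | (1E,2E,6Z,10Z,14E,16E)-N,N'-di-tert-butyl-6,11-bis({[tert-butyl(dimethyl)silyl]oxy}methyl)-2,15-bis(4-methylpent-3-en-1-yl)hexadeca-2,6,10,14-tetraene-1,16-diimine | CC(C)(C)/N=C/C(CCC=C(C)C)=C/CC/C(CO[Si](C)(C)C(C)(C)C)=C/CC/C=C(CO[Si](C)(C)C(C)(C)C)/CC/C=C(/C=N/C(C)(C)C)CCC=C(C)C
F8 | step 3 | 2,7-bis({[tert-butyl(dimethyl)silyl]oxy}methyl)octa-1,7-diene-3,6-dione | C=C(CO[Si](C)(C)C(C)(C)C)C(=O)CCC(=O)C(=C)CO[Si](C)(C)C(C)(C)C
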